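Readings and results stem from a simulated flask with made-up constants, noise included.

Read autumn first. Here is what you have:

| setting | spring | autumn | midnight | eta | zeta | gamma | epsilon |
|---|---|---|---|---|---|---|---|
| starting material | 10 mM | 10 mM | 10 mM | 10 mM | 10 mM (fed, over 20 min) | 10 mM | 10 mM |
| second substrate | 15 mM | 10 mM | 22 mM | 15.0 mM (fed, over 20 min) | 15.0 mM | 15.0 mM | 15.0 mM (fed, over 5.0 min) |
| enzyme | 6.5 µM | 6.5 µM | 6.5 µM | 6.5 µM | 6.5 µM | 6.5 µM | 6.5 µM |
| added ligand | 15 µM | 15 µM | 15 µM | 15 µM | 15 µM | 15 µM | 15 µM |
| remark | run made earlier | run made earlier | run made earlier | all else is in the flask from the start; the feed brings no volume worth counting | all else is in the flask from the start; the feed brings no volume worth counting | everything together at the start | all else is in the flask from the start; the feed brings no volume worth counting |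
| time |  |  |  | 25 min | 25 min | 25 min | 25 min |

- spring (time / min: product / %, starting material / %): 1.33: 6, 94; 4.00: 15, 83; 8.00: 23, 76; 10.0: 32, 67; 15.0: 46, 54
- autumn (time / min: product / %, starting material / %): 2.50: 10, 92; 5.00: 17, 83; 8.00: 20, 78; 15.0: 40, 59; 30.0: 65, 34
- midnight (time / min: product / %, starting material / %): 2.50: 11, 91; 5.00: 19, 80; 8.00: 31, 73; 15.0: 51, 51; 30.0: 78, 22

(each reading ± 1.5 percentage points)



* the flask with the highest amount of product, in percent of the starting material charged ("all alike" if they lie within 1.5 percentage points) (eta / zeta / gamma / epsilon / all alike)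
* final product, as a percentage of the starting material charged, in eta
* final product, as a percentage of the starting material charged, in zeta
* final product, as a percentage of the starting material charged, in gamma
* final product, as a percentage of the starting material charged, in epsilon

Call starting material A and second substrate B, assume one B goes per A, and write s = B/(A+B) for the share of B. My trial law, the same form the forecast uses, is rate = κ·A·s. In autumn B equals A the whole way, so s stays at half and A should fall first order. It does: ln(1/fraction left)/time reads 0.0352 min⁻¹ at 15.0 min and 0.0360 min⁻¹ at 30.0 min. So κ is 0.0719 min⁻¹, twice the slope.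

Now gamma. There s starts at 0.600, and holding that leaves 34.0% of A after 25 min. Put that answer back: with that much A used, the share I reckon for gamma comes out at 0.712, the mean is 0.656, and the second round gives 69.2% product.

The weak link is κ, taken from another recipe. Spring is gamma's recipe, and its last reading, with a mean share of 0.629, reforges κ, the rate over A·s, to 0.0653 min⁻¹. Gamma then keeps 34.3% of A, close to the first round, so the share stands and I commit to 65.7% product.

For the feeds, a rough rule: treat a steady feed as the whole charge dropped in at its midpoint, and keep gamma's mean share. Eta and zeta then get 47.4% and epsilon 61.9%, so gamma leads.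

The forecast also names gamma, with 67%, epsilon 64%, eta 53% and zeta 49%, and says that the pattern of the runs “fits a two-step, ping-pong-like law”. My fed flasks lie lower than its figures.

Gamma holds the most product, 66.4%, then epsilon 63.7%, eta 53.9% and zeta 50.1%.

    starting material + enzyme ⇌ starting complex (K = 190 M⁻¹, k = 667 M⁻¹ s⁻¹)
    second substrate + starting complex ⇌ ternary complex (K = 401 M⁻¹, k = 6530 M⁻¹ s⁻¹)
    ternary complex → enzyme + product (k = 1.38 s⁻¹)
    enzyme + added ligand ⇌ idle complex (K = 39000 M⁻¹, k = 120 M⁻¹ s⁻¹)

The forecast stands, but gamma's figure moves by 5 points at an enzyme charge of 5.84 µM or 7.23 µM, with the other amounts and the time held. Take κ to gamma's neighbour with 38 mM of second substrate. Its share starts at 0.792, a first round leaves 27.5% of A, and the mean share becomes 0.855. That gives 75.2% product, and the neighbour holds 76.9%.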